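**Retrosynthetic overview**

1. Ring A is a resorcinol whose free OH, aryl-ether O and C16 chain sit on alternate carbons, with a CH between each pair. This 1,3,5 pattern with one oxygen free and one etherified is what a Danheiser benzannulation gives from a 3-alkylcyclobutenone (supplying C–OH, two CH and the chain-bearing carbon) and a terminal aryloxyacetylene (supplying the C–OAr carbon and its CH neighbour).
2. Key disconnection: ring A is split into these two units, both already attached to ring B (the alkyne through the ether oxygen, the cyclobutenone through the C16 chain). One thermal operation then closes the 22-membered ring by ketene–alkyne [2+2] (bond between C–OAr and the CH lying between it and the chain carbon) and completes ring A by electrocyclisation.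
3. Precursor: the cyclobutenone comes from the chain Grignard reagent and 3-ethoxycyclobutenone; the ethynyl ether comes from the ring B phenol via its dichlorovinyl ether (trichloroethylene, then n-BuLi).
4. Ring B with its chain: 2,4-dimethoxyphenol, ortho-formylation, Wittig reaction with a C15 ylide, hydrogenation.
5. Order of rings: ring B is bought; ring A and the 22-membered ring arise together in step 10, the last ring-forming step; afterwards only two O-methyl groups are removed.

Key step: step 10

Assumption: the target has no stereocentre, so no stereocontrol is needed; 15-bromopentadecan-1-ol and 3-ethoxycyclobut-2-en-1-one are taken as catalogue compounds.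

**Route**

Step 1
Reactants: 1 2,4-dimethoxyphenol
Product: 2 2-hydroxy-3,5-dimethoxybenzaldehyde
Conditions: MgCl2, Et3N, (CH2O)n, MeCN, reflux; aq. HCl work-up
Reagents that add atoms: paraformaldehyde (as formaldehyde), C=O
Why: Magnesium-phenoxide-directed ortho-formylation (Casnati–Skattebøl reaction) should deliver formaldehyde to the only free ortho position, a second formaldehyde serving as hydride acceptor.

Step 2
Reactants: 2 2-hydroxy-3,5-dimethoxybenzaldehyde
Product: 3 2-(benzyloxy)-3,5-dimethoxybenzaldehyde
Conditions: BnBr, K2CO3, DMF, rt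
Reagents that add atoms: benzyl bromide, BrCc1ccccc1
Why: Williamson etherification masks the phenol for the ylide step with a group that the later hydrogenation removes together with the alkene.

Step 3
Reactants: 4 15-bromopentadecan-1-ol
Product: 5 (15-hydroxypentadecyl)triphenylphosphonium bromide
Conditions: PPh3, MeCN, reflux
Reagents that add atoms: triphenylphosphine, c1ccc(cc1)P(c1ccccc1)c1ccccc1
Why: SN2 quaternisation of the phosphine by the primary bromide should proceed cleanly, the hydroxyl being inert.

Step 4
Reactants: 3 2-(benzyloxy)-3,5-dimethoxybenzaldehyde; 5 (15-hydroxypentadecyl)triphenylphosphonium bromide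
Product: 7 (Z)-16-[2-(benzyloxy)-3,5-dimethoxyphenyl]hexadec-15-en-1-ol, via phosphorus ylide 6 (not isolated)
Conditions: 5, NaN(SiMe3)2 (2.0 equiv per 5), THF, 0 °C; then 3, −78 °C to rt
Reagents that add atoms: none
Why: Wittig olefination with a non-stabilised ylide (the second equivalent of base parks the hydroxyl as alkoxide) should join the C15 unit to the benzylic carbon; the mainly Z geometry is irrelevant because the alkene is hydrogenated next.

Step 5
Reactants: 7 (Z)-16-[2-(benzyloxy)-3,5-dimethoxyphenyl]hexadec-15-en-1-ol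
Product: 8 2-(16-hydroxyhexadecyl)-4,6-dimethoxyphenol
Conditions: H2 (1 atm), 10% Pd/C, EtOAc/EtOH, rt
Reagents that add atoms: none
Why: Heterogeneous hydrogenation should saturate the styrenyl alkene and hydrogenolyse the benzyl ether in one operation, leaving the methyl ethers and the primary alcohol untouched.

Step 6
Reactants: 8 2-(16-hydroxyhexadecyl)-4,6-dimethoxyphenol
Product: 9 16-[2-{[(E)-1,2-dichloroethenyl]oxy}-3,5-dimethoxyphenyl]hexadecan-1-ol
Conditions: Cl2C=CHCl (1.5 equiv), K2CO3, DMF, 70 °C, Ar
Reagents that add atoms: trichloroethylene, ClC=C(Cl)Cl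
Why: The phenoxide should add anti to dichloroacetylene formed in situ from trichloroethylene (addition then protonation) to give the E-dichlorovinyl ether, while carbonate is too weak a base to engage the primary alcohol.

Step 7
Reactants: 9 16-[2-{[(E)-1,2-dichloroethenyl]oxy}-3,5-dimethoxyphenyl]hexadecan-1-ol
Product: 10 1-(16-bromohexadecyl)-2-{[(E)-1,2-dichloroethenyl]oxy}-3,5-dimethoxybenzene
Conditions: CBr4, PPh3, CH2Cl2, 0 °C
Reagents that add atoms: tetrabromomethane, BrC(Br)(Br)Br
Why: Appel bromination converts the primary alcohol under neutral conditions that the dichlorovinyl ether and the methyl ethers tolerate.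

Step 8
Reactants: 10 1-(16-bromohexadecyl)-2-{[(E)-1,2-dichloroethenyl]oxy}-3,5-dimethoxybenzene
Product: 13 1-(16-bromohexadecyl)-2-(ethynyloxy)-3,5-dimethoxybenzene, via chloroethynyl ether 11 (not isolated), via lithium acetylide 12 (not isolated)
Conditions: n-BuLi (2.2 equiv), THF, −78 °C, 1 h; H2O quench at −78 °C
Reagents that add atoms: none
Why: Vinylic lithiation with loss of LiCl gives the chloroalkyne, chlorine–lithium exchange gives the acetylide and protonation frees the ethynyl ether (dichlorovinyl ether route to ynol ethers); at −78 °C the primary bromide should not be attacked by n-BuLi or by the acetylide.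

Step 9
Reactants: 13 1-(16-bromohexadecyl)-2-(ethynyloxy)-3,5-dimethoxybenzene; 14 3-ethoxycyclobut-2-en-1-one
Product: 19 3-{16-[2-(ethynyloxy)-3,5-dimethoxyphenyl]hexadecyl}cyclobut-2-en-1-one, via alkynylmagnesium chloride 15 (not isolated), via bis-Grignard reagent 16 (not isolated), via magnesium alkoxide adduct 17 (not isolated), via cyclobutenol 18 (not isolated)
Conditions: i-PrMgCl (1.0 equiv), THF, 0 °C to rt; Mg turnings, THF, 35 °C; 14 (1.05 equiv), −78 °C; then dilute aq. HCl to pH 3, 0 °C, 15 min; NaHCO3
Reagents that add atoms: water, O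
Why: In this Stork–Danheiser-type 1,2-addition and transposition the acidic alkyne C–H is parked as the poorly nucleophilic alkynylmagnesium chloride, the alkylmagnesium terminus adds to the carbonyl of the vinylogous ester at −78 °C, and the resulting vinylogous hemiketal should ionise and hydrolyse at pH 3 far faster than an aryl ethynyl ether is hydrated.

Step 10
Reactants: 19 3-{16-[2-(ethynyloxy)-3,5-dimethoxyphenyl]hexadecyl}cyclobut-2-en-1-one
Product: 24 macrocyclic monophenol (4,6-di-O-methyl ether of the target on ring B), via vinylketene 20 (not isolated), via vinylcyclobutenone 21 (not isolated), via dienylketene 22 (not isolated), via cyclohexadienone 23 (not isolated)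
Conditions: toluene, 110 °C, 1 mM, syringe-pump addition over 12 h, then 4 h at 110 °C, Ar
Reagents that add atoms: none
Why: Proposed new method: reversible thermal 4π electrocyclic opening of the cyclobutenone gives vinylketene 20, whose [2+2] cycloaddition with the tethered aryloxyacetylene gives 21; 4π opening of 21 to dienylketene 22, 6π electrocyclisation to 23 and tautomerisation then give phenol 24. The closest known reaction is the intermolecular Danheiser benzannulation of 3-alkylcyclobutenones with alkoxy- and siloxyacetylenes; new here are the aryloxyacetylene partner and the tethered, macrocyclising mode. The 22-membered ring closes in the ketene–alkyne [2+2] event as an end-to-end closure of an unstrained chain (bond from the ketene α-carbon to the oxygen-bearing alkyne carbon), and ring A then closes by disrotatory 6π electrocyclisation of the dienylketene onto the ketene carbon. No stereocentre has to be controlled, because the single sp3 centre of 21 is destroyed on ring opening. The regioselectivity that puts OH, O-aryl and chain on alternate carbons follows from polarity, the nucleophilic terminal CH of the ynol ether bonding to the ketene carbonyl carbon. Ring closure over oligomerisation is secured by high dilution with slow addition and by the vinylketene being a reversibly formed, low-concentration intermediate that falls back to 19 unless it meets the ynol ether, ring B offering no competing ketenophile.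

Step 11
Reactants: 24 macrocyclic monophenol (4,6-di-O-methyl ether of the target on ring B)
Product: 25 grevirobstol B
Conditions: BBr3 (6 equiv), CH2Cl2, −78 °C to rt; then H2O
Reagents that add atoms: none
Why: Lewis-acid demethylation with BBr3 (bromide attack at methyl of the boron-complexed ether) should cleave both aryl methyl ethers while the diaryl ether and the alkyl chain stay intact.

**Compound list**

1 | 2,4-dimethoxyphenol | COc1ccc(O)c(OC)c1 | starting material
2 | 2-hydroxy-3,5-dimethoxybenzaldehyde | COc1cc(C=O)c(O)c(OC)c1 | intermediate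
3 | 2-(benzyloxy)-3,5-dimethoxybenzaldehyde | COc1cc(C=O)c(OCc2ccccc2)c(OC)c1 | intermediate
4 | 15-bromopentadecan-1-ol | OCCCCCCCCCCCCCCCBr | starting material
5 | (15-hydroxypentadecyl)triphenylphosphonium bromide | [Br-].OCCCCCCCCCCCCCCC[P+](c1ccccc1)(c1ccccc1)c1ccccc1 | intermediate
6 | phosphorus ylide of 5 as its sodium alkoxide | [Na+].[O-]CCCCCCCCCCCCCCC=P(c1ccccc1)(c1ccccc1)c1ccccc1 | intermediate
7 | (Z)-16-[2-(benzyloxy)-3,5-dimethoxyphenyl]hexadec-15-en-1-ol | COc1cc(/C=C\CCCCCCCCCCCCCCO)c(OCc2ccccc2)c(OC)c1 | intermediate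
8 | 2-(16-hydroxyhexadecyl)-4,6-dimethoxyphenol | COc1cc(CCCCCCCCCCCCCCCCO)c(O)c(OC)c1 | intermediate
9 | 16-[2-{[(E)-1,2-dichloroethenyl]oxy}-3,5-dimethoxyphenyl]hexadecan-1-ol | COc1cc(CCCCCCCCCCCCCCCCO)c(O/C(Cl)=C\Cl)c(OC)c1 | intermediate
10 | 1-(16-bromohexadecyl)-2-{[(E)-1,2-dichloroethenyl]oxy}-3,5-dimethoxybenzene | COc1cc(CCCCCCCCCCCCCCCCBr)c(O/C(Cl)=C\Cl)c(OC)c1 | intermediate
11 | 1-(16-bromohexadecyl)-2-[(chloroethynyl)oxy]-3,5-dimethoxybenzene | COc1cc(CCCCCCCCCCCCCCCCBr)c(OC#CCl)c(OC)c1 | intermediate
12 | lithium acetylide of 13 | COc1cc(CCCCCCCCCCCCCCCCBr)c(OC#C[Li])c(OC)c1 | intermediate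
13 | 1-(16-bromohexadecyl)-2-(ethynyloxy)-3,5-dimethoxybenzene | COc1cc(CCCCCCCCCCCCCCCCBr)c(OC#C)c(OC)c1 | intermediate
14 | 3-ethoxycyclobut-2-en-1-one | CCOC1=CC(=O)C1 | starting material
15 | alkynylmagnesium chloride of 13 | COc1cc(CCCCCCCCCCCCCCCCBr)c(OC#C[Mg]Cl)c(OC)c1 | intermediate
16 | bis-Grignard reagent (alkylmagnesium bromide and alkynylmagnesium chloride termini) | COc1cc(CCCCCCCCCCCCCCCC[Mg]Br)c(OC#C[Mg]Cl)c(OC)c1 | intermediate
17 | magnesium alkoxide of the 1,2-adduct to 14 | COc1cc(CCCCCCCCCCCCCCCCC2(O[Mg]Br)CC(OCC)=C2)c(OC#C[Mg]Cl)c(OC)c1 | intermediate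
18 | 3-ethoxy-1-{16-[2-(ethynyloxy)-3,5-dimethoxyphenyl]hexadecyl}cyclobut-2-en-1-ol | COc1cc(CCCCCCCCCCCCCCCCC2(O)CC(OCC)=C2)c(OC#C)c(OC)c1 | intermediate
19 | 3-{16-[2-(ethynyloxy)-3,5-dimethoxyphenyl]hexadecyl}cyclobut-2-en-1-one | COc1cc(CCCCCCCCCCCCCCCCC2=CC(=O)C2)c(OC#C)c(OC)c1 | intermediate
20 | vinylketene from ring opening of 19 | COc1cc(CCCCCCCCCCCCCCCCC(=C)C=C=O)c(OC#C)c(OC)c1 | intermediate
21 | macrocyclic 3-aryloxy-4-vinylcyclobut-2-en-1-one (racemic, 22-membered ring closed) | COc1cc2CCCCCCCCCCCCCCCCC(=C)C3C(=O)C=C3Oc2c(OC)c1 | intermediate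
22 | macrocyclic dienylketene (ketenyl and vinyl groups cis across the central C=C) | COc1cc2CCCCCCCCCCCCCCCCC(=C)/C=C(\C=C=O)Oc2c(OC)c1 | intermediate
23 | macrocyclic cyclohexa-2,4-dien-1-one (keto tautomer of 24) | COc1cc2CCCCCCCCCCCCCCCCC3=CC(=CC(=O)C3)Oc2c(OC)c1 | intermediate
24 | macrocyclic monophenol: grevirobstol B with both ring B hydroxyls as methyl ethers | COc1cc2CCCCCCCCCCCCCCCCc3cc(O)cc(c3)Oc2c(OC)c1 | intermediate
25 | grevirobstol B | Oc1cc2cc(c1)Oc1c(O)cc(O)cc1CCCCCCCCCCCCCCCC2 | target

**Totals**

Total step count: 11. Longest linear sequence: 10 steps (steps 1, 2 and 4 to 11; step 3 prepares the side fragment 5).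

**Steps most likely to fail**

Step 10 (proposed new method). The closure may be lost to intermolecular capture of the vinylketene (oligomerisation), or the terminal ethynyl ether may decompose thermally before the cycloaddition. The fallback uses known chemistry, sets out from 8 and comes back at 25. Appel bromination of 8 (CBr4, PPh3, CH2Cl2) should give 2-(16-bromohexadecyl)-4,6-dimethoxyphenol F1. Bromine–magnesium exchange on 1,3-dibromo-5-methoxybenzene (i-PrMgCl·LiCl, THF, −15 °C) gives (3-bromo-5-methoxyphenyl)magnesium chloride F2. Using 2.2 equiv of F2 (the first equivalent deprotonates the phenol), Li2CuCl4-catalysed alkyl–aryl coupling with F1 (THF/NMP, 0 °C) should give 2-[16-(3-bromo-5-methoxyphenyl)hexadecyl]-4,6-dimethoxyphenol F3. Intramolecular Ullmann diaryl ether formation (CuI, N,N-dimethylglycine, Cs2CO3, dioxane, 110 °C, 2 mM) then closes the 22-membered ring by C–O bond formation to the macrocyclic trimethyl ether F4. BBr3 under the conditions of step 11 converts F4 into 25.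

Step 9. The ethynyl ether may be hydrated during the acid-promoted transposition. The alkylmagnesium terminus may also be consumed by proton transfer or Wurtz coupling, or the alkynylmagnesium end may add competitively to 14. The fallback replaces in-situ magnesiation by covalent protection, sets out from 10 and comes back at 19. Treatment of 10 with n-BuLi (2.2 equiv, THF, −78 °C) and silylation of the acetylide with i-Pr3SiOTf should give {[2-(16-bromohexadecyl)-4,6-dimethoxyphenoxy]ethynyl}tri(propan-2-yl)silane F5, whose alkyne is shielded on both sides. Magnesium insertion, addition to 14 at −78 °C and the same pH 3 hydrolysis should give 3-[16-(3,5-dimethoxy-2-{[tri(propan-2-yl)silyl]ethynyloxy}phenyl)hexadecyl]cyclobut-2-en-1-one F6. Buffered desilylation (Bu4NF, AcOH, THF, 0 °C) returns to 19.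

Step 8. The primary C–Br bond may undergo halogen–lithium exchange or Wurtz coupling with n-BuLi, or the acetylide may be alkylated on warming. The fallback introduces the bromide only after the strong-base step, sets out from 9 and comes back at 13. Treatment of 9 with n-BuLi (3.3 equiv, THF, −78 °C; the alkoxide is a spectator) should give 16-[2-(ethynyloxy)-3,5-dimethoxyphenyl]hexadecan-1-ol F7. Mesylation (MsCl, Et3N, CH2Cl2, 0 °C) gives 16-[2-(ethynyloxy)-3,5-dimethoxyphenyl]hexadecyl methanesulfonate F8, and displacement with LiBr in acetone gives 13.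

**Further compounds**

F1 | step 10 | 2-(16-bromohexadecyl)-4,6-dimethoxyphenol | COc1cc(CCCCCCCCCCCCCCCCBr)c(O)c(OC)c1
F2 | step 10 | (3-bromo-5-methoxyphenyl)magnesium chloride | COc1cc(Br)cc([Mg]Cl)c1
F3 | step 10 | 2-[16-(3-bromo-5-methoxyphenyl)hexadecyl]-4,6-dimethoxyphenol | COc1cc(CCCCCCCCCCCCCCCCc2cc(Br)cc(OC)c2)c(O)c(OC)c1
F4 | step 10 | macrocyclic trimethyl ether of grevirobstol B | COc1cc2CCCCCCCCCCCCCCCCc3cc(OC)cc(c3)Oc2c(OC)c1
F5 | step 9 | {[2-(16-bromohexadecyl)-4,6-dimethoxyphenoxy]ethynyl}tri(propan-2-yl)silane | COc1cc(CCCCCCCCCCCCCCCCBr)c(OC#C[Si](C(C)C)(C(C)C)C(C)C)c(OC)c1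
F6 | step 9 | 3-[16-(3,5-dimethoxy-2-{[tri(propan-2-yl)silyl]ethynyloxy}phenyl)hexadecyl]cyclobut-2-en-1-one | COc1cc(CCCCCCCCCCCCCCCCC2=CC(=O)C2)c(OC#C[Si](C(C)C)(C(C)C)C(C)C)c(OC)c1
F7 | step 8 | 16-[2-(ethynyloxy)-3,5-dimethoxyphenyl]hexadecan-1-ol | COc1cc(CCCCCCCCCCCCCCCCO)c(OC#C)c(OC)c1
F8 | step 8 | 16-[2-(ethynyloxy)-3,5-dimethoxyphenyl]hexadecyl methanesulfonate | COc1cc(CCCCCCCCCCCCCCCCOS(C)(=O)=O)c(OC#C)c(OC)c1
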